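**Retrosynthetic overview**
1. The target comes from one hydrogenation of a bis-O-benzyl 1,7-diarylhept-6-en-3-one, which saturates the alkene and removes both benzyl groups.
2. Both aryl–chain bonds of that enone are cut together. C1–aryl is a ketone homoenolate (nucleophilic β-carbon) plus an aryl bromide. C7–aryl is a Heck arylation of a terminal alkene. The two aryl groups are identical, so one aryl bromide is used twice.
3. The seven-carbon linchpin is 1-(but-3-enyl)cyclopropanol, a latent homoenolate, made from ethyl pent-4-enoate and EtMgBr (Kulinkovich).
4. The aryl bromide comes from O-benzylation of 4-bromoguaiacol.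
5. Rings: both arenes are bought. The only ring formed is the sacrificial cyclopropane (step 2), which is opened again in step 3.

Assumption: the SMILES has no stereocentre and no alkene, so the target is achiral and there is no enantiomer to select. The only stereo-element on the way, the E alkene of the penultimate compound, is erased in the last step.

**Route**

Step 1
Reactants: 1 4-bromo-2-methoxyphenol; 2 benzyl bromide
Product: 3 1-(benzyloxy)-4-bromo-2-methoxybenzene
Conditions: K2CO3 (1.5 equiv), DMF, 25 °C
Reagents that add atoms: benzyl bromide 2, BrCc1ccccc1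
Why: This is a Williamson ether synthesis in which the phenoxide displaces the benzylic bromide cleanly, and the benzyl group is chosen because it falls off in the hydrogenation that step 4 needs anyway.

Step 2
Reactants: 4 ethyl pent-4-enoate; 5 ethylmagnesium bromide (2.4 equiv)
Product: 6 1-(but-3-en-1-yl)cyclopropan-1-ol
Conditions: Ti(OiPr)4 (20 mol%), THF, 0 °C to rt, slow addition of 5; then sat. aq NH4Cl
Reagents that add atoms: ethylmagnesium bromide 5, CC[Mg]Br (supplies the ring CH2CH2 unit)
Why: In this Kulinkovich cyclopropanation the ethylene–titanium reagent acts as a 1,2-dicarbanion on the ester faster than it exchanges with the monosubstituted alkene, and the intramolecular alternative would need an unreasonably strained bicyclo[2.1.0]pentanol.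

Step 3
Reactants: 6 1-(but-3-en-1-yl)cyclopropan-1-ol; 3 1-(benzyloxy)-4-bromo-2-methoxybenzene (2.3 equiv)
Product: 9 (E)-1,7-bis[4-(benzyloxy)-3-methoxyphenyl]hept-6-en-3-one, via arylpalladium homoenolate 7 (not isolated), via mono-arylated heptenone 8 (not isolated)
Conditions: Pd(OAc)2 (5 mol%), XPhos (2-dicyclohexylphosphino-2',4',6'-triisopropylbiphenyl, 10 mol%), Cs2CO3 (1.3 equiv), toluene, 80 °C, 4 h; then Cy2NMe (1.5 equiv), 110 °C, 16 h, same flask
Reagents that add atoms: aryl bromide 3, COc1cc(Br)ccc1OCc1ccccc1 (two aryl groups are incorporated)
Why: Proposed new method: oxidative addition of 3 to zerovalent palladium, alkoxide exchange with 6 and strain-driven β-carbon elimination give the divalent palladium homoenolate 7, whose nucleophilic carbon β to the ketone reductively eliminates onto the normally electrophilic aryl carbon faster than it loses a β-hydride or inserts its own alkene because XPhos is bulky and the ketone oxygen chelates, and the same catalyst then performs a Mizoroki-Heck arylation of the terminal alkene of 8 after the carbonate is spent and Cy2NMe, too weak a base to support ketone α-arylation, takes over; the closest known reaction types are the palladium-catalysed cross-coupling of cyclopropanol-derived ketone homoenolates with aryl bromides and the Heck reaction with bulky monophosphines, each established separately but not run in one flask on one linchpin, and alkene positional or E/Z isomers are harmless because step 4 converges them.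

Step 4
Reactants: 9 (E)-1,7-bis[4-(benzyloxy)-3-methoxyphenyl]hept-6-en-3-one
Product: 10 1,7-bis(4-hydroxy-3-methoxyphenyl)heptan-3-one (target)
Conditions: H2 (1 atm), 10% Pd/C, EtOAc/EtOH 1:1, rt
Reagents that add atoms: none
Why: Catalytic hydrogenation combined with hydrogenolysis saturates the styrenyl alkene and cleaves both aryl benzyl ethers, while a dialkyl ketone and aryl methyl ethers are inert to Pd/C at 1 atm, and no stereocentre is created.

**Compound list**
1 | 4-bromo-2-methoxyphenol | COc1cc(Br)ccc1O | starting material
2 | benzyl bromide | BrCc1ccccc1 | starting material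
3 | 1-(benzyloxy)-4-bromo-2-methoxybenzene | COc1cc(Br)ccc1OCc1ccccc1 | intermediate
4 | ethyl pent-4-enoate | C=CCCC(=O)OCC | starting material
5 | ethylmagnesium bromide | CC[Mg]Br | starting material
6 | 1-(but-3-en-1-yl)cyclopropan-1-ol | C=CCCC1(O)CC1 | intermediate
7 | [4-(benzyloxy)-3-methoxyphenyl](3-oxohept-6-en-1-yl)palladium, the homoenolate (XPhos on the metal omitted) | C=CCCC(=O)CC[Pd]c1ccc(OCc2ccccc2)c(OC)c1 | intermediate (not isolated)
8 | 1-[4-(benzyloxy)-3-methoxyphenyl]hept-6-en-3-one | C=CCCC(=O)CCc1ccc(OCc2ccccc2)c(OC)c1 | intermediate (not isolated)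
9 | (E)-1,7-bis[4-(benzyloxy)-3-methoxyphenyl]hept-6-en-3-one | COc1cc(/C=C/CCC(=O)CCc2ccc(OCc3ccccc3)c(OC)c2)ccc1OCc1ccccc1 | intermediate
10 | 1,7-bis(4-hydroxy-3-methoxyphenyl)heptan-3-one | COc1cc(CCCCC(=O)CCc2ccc(O)c(OC)c2)ccc1O | target

**Step count**
Total steps: 4. Longest linear sequence: 3 (4 → 6 → 9 → 10, or 1 → 3 → 9 → 10).

**Three steps most likely to fail**

Step 3 is the riskiest. Possible failures are:
- a branched Heck regioisomer, which hydrogenation cannot correct
- 6-exo insertion of 7 into its own alkene
- β-hydride loss from 7
- residual ketone α-arylation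

The fallback sets out from 6 and comes back at 9. The palladium step is stopped after the 80 °C stage, using only 1.05 equiv of 3, and 8 is isolated. The C6=C7 bond is then made by olefin cross-metathesis instead of a Heck reaction. Commercial 2-methoxy-4-vinylphenol (C=Cc1ccc(O)c(OC)c1) is benzylated with 2 (K2CO3, DMF) to give 1-(benzyloxy)-2-methoxy-4-vinylbenzene F1. Compound 8 and F1 (2 equiv) are joined with the second-generation Grubbs catalyst in CH2Cl2 at 40 °C. This can only give the linear E alkene 9.

Step 2 is next. The titanium reagent may exchange with the terminal alkene, and 6 (MW 112) is volatile and easily lost on concentration. The fallback sets out from 4 and comes back at 9 by reversing the order of events.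
- The Heck arylation of 4 with 3 (Pd(OAc)2, P(o-tol)3, K2CO3, DMF, 100 °C) is done first and gives ethyl (E)-5-[4-(benzyloxy)-3-methoxyphenyl]pent-4-enoate F2.
- The Kulinkovich reaction with 5 and Ti(OiPr)4 is then run on this non-volatile ester, which has no terminal alkene. It gives 1-{(E)-4-[4-(benzyloxy)-3-methoxyphenyl]but-3-en-1-yl}cyclopropan-1-ol F3.
- A single homoenolate arylation of F3 with 3 (Pd(OAc)2, XPhos, Cs2CO3, toluene, 80 °C) delivers 9.

Step 4 is the third. Phosphine or bromide residues from step 3 can poison Pd/C, so the reaction may stall at a mono-benzyl ether, and forcing it risks reducing the ketone. The fallback sets out from 9 and comes back at 10, and separates the two tasks. Homogeneous hydrogenation with RhCl(PPh3)3 and H2 (3 atm) in toluene/EtOH reduces only the alkene and gives 1,7-bis[4-(benzyloxy)-3-methoxyphenyl]heptan-3-one F4. Lewis-acid debenzylation with BCl3 and pentamethylbenzene in CH2Cl2 at −78 °C then frees both phenols without touching the methyl ethers, giving 10.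

**Further compounds**
F1 | step 3 | 1-(benzyloxy)-2-methoxy-4-vinylbenzene | C=Cc1ccc(OCc2ccccc2)c(OC)c1
F2 | step 2 | ethyl (E)-5-[4-(benzyloxy)-3-methoxyphenyl]pent-4-enoate | CCOC(=O)CC/C=C/c1ccc(OCc2ccccc2)c(OC)c1
F3 | step 2 | 1-{(E)-4-[4-(benzyloxy)-3-methoxyphenyl]but-3-en-1-yl}cyclopropan-1-ol | OC1(CC/C=C/c2ccc(OCc3ccccc3)c(OC)c2)CC1
F4 | step 4 | 1,7-bis[4-(benzyloxy)-3-methoxyphenyl]heptan-3-one | COc1cc(CCCCC(=O)CCc2ccc(OCc3ccccc3)c(OC)c2)ccc1OCc1ccccc1
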